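## Retrosynthetic overview

1. Target 10 comes from the dearomatised acylphloroglucinol 8 in one oxidative step: PhI(OAc)2 turns the ring enol into an O-iodanyl enolate (enolonium equivalent), whose carbon is attacked by a prenyl alkene (C1–C5 bond). A cation–olefin closure (C3–C4 bond) and capture of the last cation by water follow.
2. Ring order: ring A (six-membered, from phloroglucinol) is present from the start; ring B (bridging cyclopentanone) and then ring C (cyclopentane) form in that single flask.
3. 8 comes from the aromatic 3,5-diprenyl ketone 6 by diastereoselective dearomatising C-methylation, which sets the quaternary centre C7 that controls C1 and C5.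
4. 6 comes from acylphloroglucinol 4 and two prenyl bromide 5; 4 comes from phloroglucinol 1 and (R)-2-methylbutanoic acid 2.

Assumptions: the side chain of the given SMILES is (R), and (R)-2-methylbutanoic acid 2 is bought as the single enantiomer; 8 and 9 are drawn as one tautomer of a fast-equilibrating enol set.
Target numbering (tricyclo[5.3.1.0^1,5]undecane): C1 bridgehead carrying both ring ketones, C2 CH2, C3 CH bearing the 2-hydroxypropan-2-yl group, C4 CMe2, C5 ring-fusion CH, C6 CH2, C7 methyl-bearing bridgehead, C8 enol carbon, C9 acyl-bearing carbon, C10 ring ketone, C11 bridging ketone.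

## Route

Step 1
Reactants: 1 phloroglucinol; 2 (R)-2-methylbutanoic acid
Product: 4 (2R)-2-methyl-1-(2,4,6-trihydroxyphenyl)butan-1-one, via (R)-2-methylbutanoyl chloride 3 (not isolated)
Conditions: (COCl)2, DMF (cat.), CH2Cl2, 0 °C → rt; then 1, AlCl3 (4 equiv), PhNO2, 0 °C → rt; aq. HCl
Reagents that add atoms: none
Why: Friedel–Crafts acylation of the very electron-rich triol stops after one acyl group because the ketone deactivates the ring, and the acid chloride is made and used cold without base so the α-stereocentre is not enolised (no new stereocentre).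

Step 2
Reactants: 4 (2R)-2-methyl-1-(2,4,6-trihydroxyphenyl)butan-1-one; 5 prenyl bromide (2.1 equiv)
Product: 6 (2R)-2-methyl-1-[2,4,6-trihydroxy-3,5-bis(3-methylbut-2-en-1-yl)phenyl]butan-1-one
Conditions: 10% aq. KOH, 0 °C, 2 h; then aq. HCl
Reagents that add atoms: prenyl bromide 5, CC(C)=CCBr
Why: Phenolate C-alkylation (C-prenylation) in water, where hydrogen bonding to the phenolate oxygens favours carbon attack, puts one prenyl group on each of the two free ring carbons; no stereocentre is formed and the side-chain centre is not acidic in the polyphenolate.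

Step 3
Reactants: 6 (2R)-2-methyl-1-[2,4,6-trihydroxy-3,5-bis(3-methylbut-2-en-1-yl)phenyl]butan-1-one; 7 iodomethane
Product: 8 (6R)-3,5-dihydroxy-6-methyl-2-[(2R)-2-methylbutanoyl]-4,6-bis(3-methylbut-2-en-1-yl)cyclohexa-2,4-dien-1-one
Conditions: MeI (1.2 equiv), CsOH·H2O (3 equiv), N-(9-anthracenylmethyl)-O-allylcinchonidinium bromide (10 mol%), toluene/CH2Cl2 3:1, −50 °C; then aq. HCl
Reagents that add atoms: iodomethane 7, CI
Why: Proposed new method: asymmetric phase-transfer alkylative dearomatisation; the two prenyl-bearing ring carbons of 6 are equivalent, so methylation gives one constitution and only the face has to be chosen, and in the non-polar medium the phenolate reacts as a tight ion pair with the chiral cinchonidinium cation, which shields one diastereotopic face and delivers MeI to give the (6R) quaternary centre (the cinchonine-derived pseudoenantiomer is used if the observed sense is opposite); closest known chemistry is the chiral phase-transfer alkylative dearomatisation of 3,5-diprenyl acylphloroglucinols with enal electrophiles, cinchona phase-transfer C-methylation of stabilised enolates, and the racemic NaOMe/MeI dearomatising methylation of this substrate class.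

Step 4
Reactants: 8 (6R)-3,5-dihydroxy-6-methyl-2-[(2R)-2-methylbutanoyl]-4,6-bis(3-methylbut-2-en-1-yl)cyclohexa-2,4-dien-1-one
Product: 10 (1S,3S,5S,7S)-8-hydroxy-3-(2-hydroxypropan-2-yl)-4,4,7-trimethyl-9-[(2R)-2-methylbutanoyl]tricyclo[5.3.1.0^1,5]undec-8-ene-10,11-dione, via iodanyl enolate 9 (not isolated)
Conditions: PhI(OAc)2 (1.1 equiv), (CF3)2CHOH/H2O 10:1 (0.01 M), 0 °C, 15 min; preparative HPLC
Reagents that add atoms: water, O
Why: Proposed new method: hypervalent-iodine enolonium-triggered cation–olefin bicyclisation; ligand exchange gives O-iodanyl enolate 9, whose prenyl-bearing enol carbon (the acyl-bearing carbon is the less nucleophilic centre of a hydrogen-bonded triketone) is attacked by the alkene of the prenyl group on the quaternary carbon as PhI leaves, joining an enol carbon and an alkene carbon that are both normally nucleophilic; this 5-exo closure can only occur on the face carrying that prenyl chain (fixing C1 from C7) and places the new tertiary cation exo, away from the enol bridge (setting C5), a second 5-exo closure onto the other prenyl alkene forms ring C and sets C3 with little facial bias (about 1:1 expected, C3 epimer removed by HPLC), and water captures the final tertiary cation as the carbinol; closest known chemistry is the PhI(OAc)2/fluoro-alcohol oxidative cation–olefin cyclisation of phenols and the Mn(OAc)3/Cu(OAc)2 oxidative cyclisation of this same substrate class to the same tricyclic skeleton.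

## Compound list

1 | phloroglucinol (benzene-1,3,5-triol) | Oc1cc(O)cc(O)c1 | starting material
2 | (R)-2-methylbutanoic acid | CC[C@@H](C)C(=O)O | starting material
3 | (R)-2-methylbutanoyl chloride | CC[C@@H](C)C(Cl)=O | intermediate (not isolated)
4 | (2R)-2-methyl-1-(2,4,6-trihydroxyphenyl)butan-1-one | CC[C@@H](C)C(=O)c1c(O)cc(O)cc1O | intermediate
5 | prenyl bromide (1-bromo-3-methylbut-2-ene) | CC(C)=CCBr | starting material
6 | (2R)-2-methyl-1-[2,4,6-trihydroxy-3,5-bis(3-methylbut-2-en-1-yl)phenyl]butan-1-one | CC[C@@H](C)C(=O)c1c(O)c(CC=C(C)C)c(O)c(CC=C(C)C)c1O | intermediate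
7 | iodomethane | CI | starting material
8 | (6R)-3,5-dihydroxy-6-methyl-2-[(2R)-2-methylbutanoyl]-4,6-bis(3-methylbut-2-en-1-yl)cyclohexa-2,4-dien-1-one | CC[C@@H](C)C(=O)C1=C(O)C(CC=C(C)C)=C(O)[C@@](C)(CC=C(C)C)C1=O | intermediate
9 | (6R)-5-{[acetoxy(phenyl)-λ3-iodanyl]oxy}-3-hydroxy-6-methyl-2-[(2R)-2-methylbutanoyl]-4,6-bis(3-methylbut-2-en-1-yl)cyclohexa-2,4-dien-1-one | CC[C@@H](C)C(=O)C1=C(O)C(CC=C(C)C)=C(OI(OC(C)=O)c2ccccc2)[C@@](C)(CC=C(C)C)C1=O | intermediate (not isolated)
10 | (1S,3S,5S,7S)-8-hydroxy-3-(2-hydroxypropan-2-yl)-4,4,7-trimethyl-9-[(2R)-2-methylbutanoyl]tricyclo[5.3.1.0^1,5]undec-8-ene-10,11-dione | CC[C@@H](C)C(=O)C1=C(O)[C@]2(C)C[C@H]3C(C)(C)[C@@H](C(C)(C)O)C[C@@]3(C1=O)C2=O | target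

## Step count

Total steps: 4. Longest linear sequence: 4.

## Steps most likely to fail, with fallbacks

Step 4 (enolonium cascade). Risks are capture of a cation before the second ring closure, over-oxidation, and the unselective C3 centre. The fallback sets out from 8 and comes back at 10. Mn(OAc)3·2H2O (2.2 equiv) with Cu(OAc)2·H2O (1 equiv) in AcOH at rt runs the same two ring closures as one-electron steps and ends by oxidative elimination, giving (1S,3R,5S,7S)-8-hydroxy-4,4,7-trimethyl-9-[(2R)-2-methylbutanoyl]-3-(prop-1-en-2-yl)tricyclo[5.3.1.0^1,5]undec-8-ene-10,11-dione F1 (same spatial arrangement as 10; its C3 epimer is removed by HPLC). Markovnikov hydration of the isopropenyl group with Co(acac)2 (cat.), PhSiH3 and O2 in iPrOH then gives 10.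

Step 3 (diastereoselective methylation). Risks are low diastereoselectivity, O-methylation and double methylation. The fallback sets out from 6 and comes back at 8. Methylation without a chiral catalyst (NaOMe, MeI, MeOH, 0 °C → rt) gives 8 together with its C6 epimer, (6S)-3,5-dihydroxy-6-methyl-2-[(2R)-2-methylbutanoyl]-4,6-bis(3-methylbut-2-en-1-yl)cyclohexa-2,4-dien-1-one F2, about 1:1. Because both carry the (R) side chain they are diastereomers and are separated by preparative HPLC on an amylose tris(3,5-dimethylphenylcarbamate) phase; if they co-elute, the pair is taken through step 4 and the separation is done at the stage of 10.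

Step 2 (double C-prenylation). Risks are mono- and tri-prenylation and O-alkylation, which lower the yield. The fallback sets out from 4 and comes back at 6. Acid-mediated Friedel–Crafts prenylation of the neutral phenol with 2-methylbut-3-en-2-ol (2.2 equiv) and BF3·OEt2 in dioxane at rt goes through the prenyl cation instead of phenolate alkylation and avoids base and O-alkylation. It leads directly to 6 and makes no new compound (F0).

## Further compounds

F1 | step 4 | (1S,3R,5S,7S)-8-hydroxy-4,4,7-trimethyl-9-[(2R)-2-methylbutanoyl]-3-(prop-1-en-2-yl)tricyclo[5.3.1.0^1,5]undec-8-ene-10,11-dione | CC[C@@H](C)C(=O)C1=C(O)[C@]2(C)C[C@H]3C(C)(C)[C@@H](C(C)=C)C[C@@]3(C1=O)C2=O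
F2 | step 3 | (6S)-3,5-dihydroxy-6-methyl-2-[(2R)-2-methylbutanoyl]-4,6-bis(3-methylbut-2-en-1-yl)cyclohexa-2,4-dien-1-one | CC[C@@H](C)C(=O)C1=C(O)C(CC=C(C)C)=C(O)[C@](C)(CC=C(C)C)C1=O
F0 | step 2 | none | none
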